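**Retrosynthetic overview**

1. Target ⇐ C15 acid reduced to the allylic alcohol and C8–Br exchanged for C8–CH3 ⇐ an 8-bromo-Δ8 triester in which ring B is complete.
2. Ring B (C5–C6–C7–C8–C9–C10) ⇐ one-carbon ring expansion of the cyclopentene C5–C6–C7=C9–C10 of a trans-hydrindene: dibromocarbene delivers C8 across C7=C9, Ag+ opens the cyclopropane to the C7–C8–C9 allyl cation, acetate enters at C7. Enabling feature: in ring B the allylic acetate carbon C7 lies between C6, whose β-isovalerate is trans-diaxial to the 7α-acetate, and the tetrasubstituted C8=C9 alkene, whose C8 carries only a one-carbon substituent.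
3. C9–C11 bond ⇐ Negishi coupling of a C9 enol triflate with a C11–C15 alkylzinc; C15 is masked as an enoate so that the side-chain alkene is inert to the carbene.
4. trans-Hydrindane core ⇐ (S)-Hajos–Parrish ketone: deconjugative C4 gem-dimethylation (gives C5=C6), C3 ketone to C2=C3, double hydroboration on the α face sets C2, C5 and C6 from C10; C6 is then inverted by oxidation and Luche reduction.
5. Ring order: ring A and the five-membered proto-ring B are bought with the Hajos–Parrish ketone (C10 from proline catalysis); ring B reaches its final size last.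

Key step: step 18

Remark: labdane numbering is used for all intermediates (ring A = C1–C5 and C10; proto-ring B = C5, C6, C7, C9, C10; C8 enters in step 18; side chain C11–C15); α is the face opposite the C10 methyl group, β the same face.
Assumption: the SMILES encodes the normal labdane series (10S; 2α-OAc, 5α-H, 6β-isovalerate, 7α-OAc, 13E), which corresponds to (S)-Hajos–Parrish ketone.

**Route**

Step 1
Reactants: 1 (S)-Hajos–Parrish ketone
Product: 2 C9 ethylene ketal of the Hajos–Parrish ketone (C3 enone kept)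
Conditions: HOCH2CH2OH, p-TsOH (cat.), 4 Å MS, CH2Cl2, rt
Reagents that add atoms: ethylene glycol OCCO
Why: Acid-catalysed ketalisation should be selective for the saturated cyclopentanone carbonyl (C9) over the less electrophilic vinylogous C3 enone carbonyl; no stereocentre is formed and C10 (S) is bought with the starting material.

Step 2
Reactants: 2 C9 ethylene ketal of the Hajos–Parrish ketone
Product: 3 4,4-dimethyl-3-oxo-5-ene C9 ketal
Conditions: t-BuOK, MeI, t-BuOH/THF, 0 °C → rt
Reagents that add atoms: iodomethane CI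
Why: Thermodynamic deprotonation gives the extended dienolate, which is methylated twice at C4 (deconjugative α,α-dialkylation of an enone), so that the double bond moves to the ring-fusion position C5=C6; C4 is not stereogenic.

Step 3
Reactants: 3 4,4-dimethyl-3-oxo-5-ene C9 ketal
Product: 4 C3 enol triflate (2,5-diene) C9 ketal
Conditions: KHMDS, PhNTf2, THF, −78 → 0 °C
Reagents that add atoms: N-phenylbis(trifluoromethanesulfonimide) O=S(=O)(N(c1ccccc1)S(=O)(=O)C(F)(F)F)C(F)(F)F
Why: Enolisation is possible only toward C2 because C4 is quaternary, and O-sulfonylation of the enolate gives the enol triflate (enol triflate formation).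

Step 4
Reactants: 4 C3 enol triflate (2,5-diene) C9 ketal
Product: 5 4,4-dimethyl-2,5-diene C9 ketal
Conditions: Pd(OAc)2 (cat.), PPh3, HCO2H, n-Bu3N, DMF, 60 °C
Reagents that add atoms: none
Why: Palladium-catalysed formate reduction of the enol triflate replaces OTf by H and leaves the C2=C3 double bond in place; no stereocentre is formed.

Step 5
Reactants: 5 4,4-dimethyl-2,5-diene C9 ketal
Product: 7 2α,6α-diol C9 ketal (5α-H trans-hydrindane), via mixed bis-borane 6 (not isolated)
Conditions: 9-BBN, THF, 65 °C; then BH3·THF, 0 °C → rt; then NaOH, H2O2, 0 °C → rt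
Reagents that add atoms: hydrogen peroxide OO
Why: Sequential hydroboration–oxidation, in which 9-BBN adds to the disubstituted C2=C3 bond with boron at C2 (away from the quaternary C4) and BH3 then adds to the hindered C5=C6 bond with boron at C6; both syn additions should occur on the α face opposite the axial C10 methyl group, so that C2 (α-OH), C5 (α-H, trans ring fusion) and C6 (α-OH) are set by substrate control from C10, and oxidation proceeds with retention.

Step 6
Reactants: 7 2α,6α-diol C9 ketal
Product: 8 2α,6α-bis(TBS ether) C9 ketal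
Conditions: TBSCl, imidazole, DMAP (cat.), DMF, 40 °C
Reagents that add atoms: tert-butyldimethylsilyl chloride CC(C)(C)[Si](C)(C)Cl
Why: Silyl ether formation on both secondary alcohols; no selectivity between them is needed and no stereocentre is touched.

Step 7
Reactants: 8 2α,6α-bis(TBS ether) C9 ketal
Product: 9 2α,6α-bis(TBSO) 9-ketone
Conditions: PPTS, acetone/H2O, 60 °C
Reagents that add atoms: water O
Why: Mild acid-catalysed hydrolysis of the dioxolane, under which secondary TBS ethers should survive and the β-silyloxy ketone should not eliminate.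

Step 8
Reactants: 9 2α,6α-bis(TBSO) 9-ketone
Product: 10 2α,6α-bis(TBSO) 7-en-9-yl triflate
Conditions: Tf2O, 2,6-di-tert-butyl-4-methylpyridine, CH2Cl2, 0 °C → rt
Reagents that add atoms: trifluoromethanesulfonic anhydride O=S(=O)(OS(=O)(=O)C(F)(F)F)C(F)(F)F
Why: Enol triflate formation by O-sulfonylation of the ketone and loss of the only α-proton (C7, since C10 is quaternary); no enolate is generated, so β-elimination of the C6 silyloxy group should be avoided.

Step 9
Reactants: 11 tert-butyl(but-3-yn-1-yloxy)dimethylsilane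
Product: 13 2-(trimethylsilyl)ethyl (E)-5-(TBSO)-3-methylpent-2-enoate, via alkenylalane 12 (not isolated)
Conditions: Me3Al, Cp2ZrCl2 (cat.), CH2Cl2, 0 °C → rt; then ClCO2CH2CH2SiMe3, 0 °C → rt
Reagents that add atoms: trimethylaluminium C[Al](C)C; 2-(trimethylsilyl)ethyl chloroformate C[Si](C)(C)CCOC(Cl)=O
Why: Zirconium-catalysed carboalumination (Negishi) adds methyl and aluminium syn across the terminal alkyne with aluminium at the terminus, and acylation of the alkenylalane with retention fixes the (E)-C13=C14 geometry.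

Step 10
Reactants: 13 2-(trimethylsilyl)ethyl (E)-5-(TBSO)-3-methylpent-2-enoate
Product: 14 2-(trimethylsilyl)ethyl (E)-5-hydroxy-3-methylpent-2-enoate
Conditions: AcOH/THF/H2O (3:1:1), rt
Reagents that add atoms: none
Why: Mild acidic hydrolysis of the primary silyl ether; the (E)-hydroxy enoate cannot lactonise and the TMSE ester is stable to acid.

Step 11
Reactants: 14 2-(trimethylsilyl)ethyl (E)-5-hydroxy-3-methylpent-2-enoate
Product: 15 2-(trimethylsilyl)ethyl (E)-5-iodo-3-methylpent-2-enoate
Conditions: I2, PPh3, imidazole, CH2Cl2, 0 °C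
Reagents that add atoms: iodine II
Why: Appel-type iodination of the primary alcohol; the enoate geometry is not affected.

Step 12
Reactants: 10 2α,6α-bis(TBSO) 7-en-9-yl triflate + 15 2-(trimethylsilyl)ethyl (E)-5-iodo-3-methylpent-2-enoate
Product: 17 2α,6α-bis(TBSO) 7-ene carrying the C11–C15 TMSE enoate chain at C9, via alkylzinc iodide 16 (not isolated)
Conditions: Zn dust (TMSCl/BrCH2CH2Br-activated), LiCl, THF, 40 °C; then 10, PdCl2(dppf) (cat.), THF/NMP, 50 °C
Reagents that add atoms: none
Why: Negishi sp3–sp2 cross-coupling, in which zinc insertion tolerates the ester and the bidentate ligand suppresses β-hydride elimination, forms the C9–C11 bond at the neopentyl alkenyl triflate; no stereocentre is touched.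

Step 13
Reactants: 17 2α,6α-bis(TBSO) 7-ene TMSE enoate
Product: 18 2α,6α-diol 7-ene TMSE enoate
Conditions: HF·pyridine, pyridine, THF, 0 °C → rt
Reagents that add atoms: none
Why: Buffered HF cleaves both secondary silyl ethers, while the TMSE ester, which needs unsolvated fluoride to fragment, should remain.

Step 14
Reactants: 18 2α,6α-diol 7-ene TMSE enoate
Product: 19 2α-hydroxy 7-en-6-one TMSE enoate
Conditions: MnO2 (activated), CH2Cl2, rt
Reagents that add atoms: none
Why: Manganese dioxide oxidises only the allylic C6 alcohol and leaves the saturated C2 alcohol; under these neutral conditions the C5 stereocentre α to the new carbonyl should not epimerise.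

Step 15
Reactants: 19 2α-hydroxy 7-en-6-one TMSE enoate
Product: 20 2α,6β-diol 7-ene TMSE enoate
Conditions: NaBH4, CeCl3·7H2O, MeOH, −78 °C
Reagents that add atoms: none
Why: Luche 1,2-reduction, in which hydride should attack the C6 carbonyl from the α face, opposite the C10 methyl and the 4β-methyl group, to give the 6β allylic alcohol.

Step 16
Reactants: 20 2α,6β-diol 7-ene TMSE enoate
Product: 21 2α-acetoxy 6β-hydroxy 7-ene TMSE enoate
Conditions: Ac2O (1.1 equiv), pyridine, CH2Cl2, 0 °C
Reagents that add atoms: acetic anhydride CC(=O)OC(C)=O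
Why: Selective acylation of the unhindered equatorial C2 hydroxyl; the C6β hydroxyl, flanked by the ring fusion and syn to two methyl groups, should react much more slowly.

Step 17
Reactants: 21 2α-acetoxy 6β-hydroxy 7-ene TMSE enoate
Product: 22 2α-acetoxy 6β-isovaleryloxy 7-ene TMSE enoate
Conditions: isovaleryl chloride, Et3N, DMAP, CH2Cl2, 0 °C → rt
Reagents that add atoms: 3-methylbutanoyl chloride CC(C)CC(Cl)=O
Why: DMAP-catalysed acylation places the isovalerate on C6 while that oxygen is still on the five-membered ring and not yet 1,3-diaxial to two methyl groups; configuration is retained.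

Step 18
Reactants: 22 2α-acetoxy 6β-isovaleryloxy 7-ene TMSE enoate
Product: 25 8-bromo-2α,7α-diacetoxy-6β-isovaleryloxy 8-ene TMSE enoate (ring B six-membered), via dibromocyclopropane 23 (not isolated), via acyloxonium acetate 24 (not isolated)
Conditions: CHBr3, 50% aq NaOH, BnEt3NCl (cat.), CH2Cl2, 0 °C; phase separation and solvent switch; then AgOAc, AcOH/Ac2O (10:1), 45 °C, dark
Reagents that add atoms: bromoform BrC(Br)Br; silver(I) acetate CC(=O)[O-].[Ag+]
Why: Phase-transfer dibromocarbene addition should occur at the electron-rich C7=C9 bond from the α face (opposite the C10 methyl and the C6β ester) and leave the electron-poor enoate alkene untouched, giving 23; Ag+ then abstracts the endo bromide and the cyclopropyl cation opens in the thermally allowed disrotatory sense (Woodward–Hoffmann–DePuy rule) with cleavage of the C7–C9 bond to the 8-bromoallyl cation C7–C8–C9 of the new six-membered ring. The closest known reaction type is the silver-promoted solvolytic ring expansion of 6,6-dibromobicyclo[3.1.0]hexanes to 2-bromocyclohex-2-enyl acetates, combined with Prévost-type acyloxy participation. Ring B is not closed by a new ring bond but arises by scission of the bond shared by the three- and five-membered rings (net insertion of C8 between C7 and C9), while the transient dioxolanylium ring closes by attack of the isovalerate carbonyl oxygen on C7 (five-membered neighbouring-group closure) and is reopened. The only new stereocentre, C7, is controlled by the C6β isovalerate: the ester bridges the β face and acetate opens 24 at the allylic carbon C7 from the α face, which gives the trans-diaxial 6β-acyloxy/7α-acetoxy pair. The step needs regioselectivity for C7 over the tertiary terminus C9 and fidelity of the two different acyl groups; these should be secured by the participating ester on the adjacent C6, by the quaternary C10 that shields C9, by the more stable tetrasubstituted C8=C9 alkene of the product, and by the anhydrous medium that prevents hydrolysis of 24 to a cis-hydroxy ester.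

Step 19
Reactants: 25 8-bromo-2α,7α-diacetoxy-6β-isovaleryloxy 8-ene TMSE enoate
Product: 26 TMSE ester of 2α,7α-diacetoxy-6β-isovaleryloxylabda-8,13E-dien-15-oic acid
Conditions: MeZnCl, Pd(P(t-Bu)3)2 (cat.), THF/NMP, 40 °C
Reagents that add atoms: methylzinc chloride C[Zn]Cl
Why: Negishi methylation of the alkenyl bromide installs C17, since oxidative addition into the C–Br bond should outrun ionisation of the hindered allylic acetate and methylzinc tolerates the four esters; no stereocentre is touched.

Step 20
Reactants: 26 TMSE ester of 2α,7α-diacetoxy-6β-isovaleryloxylabda-8,13E-dien-15-oic acid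
Product: 27 2α,7α-diacetoxy-6β-isovaleryloxylabda-8,13E-dien-15-oic acid
Conditions: TBAF, THF, 0 °C; then aq NH4Cl
Reagents that add atoms: none
Why: Fluoride-induced fragmentation of the 2-(trimethylsilyl)ethyl ester is fast at 0 °C and should leave the acetates and the isovalerate, which have no free neighbouring hydroxyl to migrate to.

Step 21
Reactants: 27 2α,7α-diacetoxy-6β-isovaleryloxylabda-8,13E-dien-15-oic acid
Product: 29 2α,7α-diacetoxy-6β-(3-methylbutanoyloxy)labda-8,13E-dien-15-ol (CNP0257091.1), via mixed carbonic anhydride 28 (not isolated)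
Conditions: i-BuOCOCl, N-methylmorpholine, THF, −15 °C; then NaBH4, H2O, −15 → 0 °C
Reagents that add atoms: none
Why: Mixed-anhydride activation followed by borohydride reduction converts only the carboxylic acid into the primary allylic alcohol (1,2-reduction), because alkyl esters are inert to NaBH4 under these conditions; the 13E geometry is kept.

**Compound list**

1 | (S)-Hajos–Parrish ketone, (7aS)-7a-methyl-2,3,7,7a-tetrahydro-1H-indene-1,5(6H)-dione | C[C@]12CCC(=O)C=C1CCC2=O | starting material
2 | C9 ethylene ketal of 1 (3-oxo-4-ene) | C[C@]12CCC(=O)C=C1CCC23OCCO3 | intermediate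
3 | 4,4-dimethyl-3-oxo-5-ene C9 ketal | C[C@]12CCC(=O)C(C)(C)C1=CCC23OCCO3 | intermediate
4 | 3-triflyloxy-4,4-dimethyl-2,5-diene C9 ketal | C[C@]12CC=C(OS(=O)(=O)C(F)(F)F)C(C)(C)C1=CCC23OCCO3 | intermediate
5 | 4,4-dimethyl-2,5-diene C9 ketal | C[C@]12CC=CC(C)(C)C1=CCC23OCCO3 | intermediate
6 | mixed bis-borane (2α-(9-BBN), 6α-BH2, 5α-H) C9 ketal | C[C@]12C[C@@H](B3C4CCCC3CCC4)CC(C)(C)[C@@H]1[C@@H](B)CC23OCCO3 | intermediate
7 | 2α,6α-diol C9 ketal (5α-H, 10β-Me trans-hydrindane) | C[C@]12C[C@@H](O)CC(C)(C)[C@@H]1[C@@H](O)CC23OCCO3 | intermediate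
8 | 2α,6α-bis(TBS ether) C9 ketal | C[C@]12C[C@@H](O[Si](C)(C)C(C)(C)C)CC(C)(C)[C@@H]1[C@@H](O[Si](C)(C)C(C)(C)C)CC23OCCO3 | intermediate
9 | 2α,6α-bis(TBSO) 9-ketone | C[C@]12C[C@@H](O[Si](C)(C)C(C)(C)C)CC(C)(C)[C@@H]1[C@@H](O[Si](C)(C)C(C)(C)C)CC2=O | intermediate
10 | 2α,6α-bis(TBSO) 7-en-9-yl triflate | C[C@]12C[C@@H](O[Si](C)(C)C(C)(C)C)CC(C)(C)[C@@H]1[C@@H](O[Si](C)(C)C(C)(C)C)C=C2OS(=O)(=O)C(F)(F)F | intermediate
11 | tert-butyl(but-3-yn-1-yloxy)dimethylsilane | C#CCCO[Si](C)(C)C(C)(C)C | starting material
12 | (E)-[4-(TBSO)-2-methylbut-1-enyl]dimethylalane | C[Al](C)/C=C(\C)CCO[Si](C)(C)C(C)(C)C | intermediate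
13 | 2-(trimethylsilyl)ethyl (E)-5-(TBSO)-3-methylpent-2-enoate | CC(C)(C)[Si](C)(C)OCC/C(C)=C/C(=O)OCC[Si](C)(C)C | intermediate
14 | 2-(trimethylsilyl)ethyl (E)-5-hydroxy-3-methylpent-2-enoate | OCC/C(C)=C/C(=O)OCC[Si](C)(C)C | intermediate
15 | 2-(trimethylsilyl)ethyl (E)-5-iodo-3-methylpent-2-enoate | ICC/C(C)=C/C(=O)OCC[Si](C)(C)C | intermediate
16 | alkylzinc iodide derived from 15 | I[Zn]CC/C(C)=C/C(=O)OCC[Si](C)(C)C | intermediate
17 | 2α,6α-bis(TBSO) 7-ene with the C11–C15 TMSE enoate chain on C9 | C[C@]12C[C@@H](O[Si](C)(C)C(C)(C)C)CC(C)(C)[C@@H]1[C@@H](O[Si](C)(C)C(C)(C)C)C=C2CC/C(C)=C/C(=O)OCC[Si](C)(C)C | intermediate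
18 | 2α,6α-diol 7-ene TMSE enoate | C[C@]12C[C@@H](O)CC(C)(C)[C@@H]1[C@@H](O)C=C2CC/C(C)=C/C(=O)OCC[Si](C)(C)C | intermediate
19 | 2α-hydroxy 7-en-6-one TMSE enoate | C[C@]12C[C@@H](O)CC(C)(C)[C@@H]1C(=O)C=C2CC/C(C)=C/C(=O)OCC[Si](C)(C)C | intermediate
20 | 2α,6β-diol 7-ene TMSE enoate | C[C@]12C[C@@H](O)CC(C)(C)[C@@H]1[C@H](O)C=C2CC/C(C)=C/C(=O)OCC[Si](C)(C)C | intermediate
21 | 2α-acetoxy 6β-hydroxy 7-ene TMSE enoate | C[C@]12C[C@@H](OC(C)=O)CC(C)(C)[C@@H]1[C@H](O)C=C2CC/C(C)=C/C(=O)OCC[Si](C)(C)C | intermediate
22 | 2α-acetoxy 6β-isovaleryloxy 7-ene TMSE enoate | C[C@]12C[C@@H](OC(C)=O)CC(C)(C)[C@@H]1[C@H](OC(=O)CC(C)C)C=C2CC/C(C)=C/C(=O)OCC[Si](C)(C)C | intermediate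
23 | dibromocyclopropane of 22 (C8Br2 bridging C7 and C9 on the α face) | C[C@]12C[C@@H](OC(C)=O)CC(C)(C)[C@@H]1[C@H](OC(=O)CC(C)C)[C@H]3C(Br)(Br)[C@@]23CC/C(C)=C/C(=O)OCC[Si](C)(C)C | intermediate
24 | 6β,7β-bridged 2-isobutyl-1,3-dioxolan-2-ylium acetate of the ring-expanded 8-bromo-8-ene | CC(=O)O[C@H]1CC(C)(C)[C@@H]2[C@@H]3OC(CC(C)C)=[O+][C@@H]3C(Br)=C(CC/C(C)=C/C(=O)OCC[Si](C)(C)C)[C@@]2(C)C1.CC(=O)[O-] | intermediate
25 | 8-bromo-2α,7α-diacetoxy-6β-isovaleryloxy 8-ene TMSE enoate (17-nor-labdane with Br on C8) | CC(=O)O[C@H]1CC(C)(C)[C@@H]2[C@H](OC(=O)CC(C)C)[C@@H](OC(C)=O)C(Br)=C(CC/C(C)=C/C(=O)OCC[Si](C)(C)C)[C@@]2(C)C1 | intermediate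
26 | 2-(trimethylsilyl)ethyl 2α,7α-diacetoxy-6β-isovaleryloxylabda-8,13E-dien-15-oate | CC(=O)O[C@H]1CC(C)(C)[C@@H]2[C@H](OC(=O)CC(C)C)[C@@H](OC(C)=O)C(C)=C(CC/C(C)=C/C(=O)OCC[Si](C)(C)C)[C@@]2(C)C1 | intermediate
27 | 2α,7α-diacetoxy-6β-isovaleryloxylabda-8,13E-dien-15-oic acid | CC(=O)O[C@H]1CC(C)(C)[C@@H]2[C@H](OC(=O)CC(C)C)[C@@H](OC(C)=O)C(C)=C(CC/C(C)=C/C(O)=O)[C@@]2(C)C1 | intermediate
28 | isobutyl carbonic mixed anhydride of 27 | CC(=O)O[C@H]1CC(C)(C)[C@@H]2[C@H](OC(=O)CC(C)C)[C@@H](OC(C)=O)C(C)=C(CC/C(C)=C/C(=O)OC(=O)OCC(C)C)[C@@]2(C)C1 | intermediate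
29 | 2α,7α-diacetoxy-6β-(3-methylbutanoyloxy)labda-8,13E-dien-15-ol (CNP0257091.1) | CC(=O)O[C@H]1CC(C)(C)[C@@H]2[C@H](OC(=O)CC(C)C)[C@@H](OC(C)=O)C(C)=C(CC/C(C)=C/CO)[C@@]2(C)C1 | target

**Step count and risks**

Total step count: 21. Longest linear sequence: 18 steps (steps 1–8 and 12–21); the side-chain branch is steps 9–11.

Steps most likely to fail:

Step 18. Carbene transfer to the hindered C7=C9 alkene, which is deactivated by the allylic ester, may be slow, and the C2 acetate may be partly saponified by the two-phase base. In the silver stage the free allyl cation may be captured at C9 or lose a proton to give dienes. The fallback separates carbene transfer, ring expansion and C–O bond formation; it sets out from 20 and comes back at 25. Dibromocarbene (CHBr3, aq NaOH, BnEt3NCl, 0 °C) is added to diol 20, whose alkene carries no allylic ester and which has no acetate, to give the dibromocyclopropane 2α,6β-diol F1. Ac2O/pyridine at 0 °C should give its 2-acetate F2, and isovaleryl chloride/DMAP then gives 23, which is isolated here. Heating 23 in toluene at 90 °C should bring about the thermal electrocyclic opening with internal return of bromide anti to the ester, giving the 7α,8-dibromo-8-ene triester F3. Bu4NOAc in acetone at 40 °C should then replace the allylic bromide with net retention through the same acyloxonium ion 24, without a free cation, to give 25.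

Step 8. The O-triflyl oxocarbenium intermediate next to the quaternary C10 may undergo a Wagner–Meerwein shift of the C10 methyl group, or the C6 silyloxy group may be lost by elimination. The fallback sets out from 9 and comes back at 17. Ketone 9 is condensed with hydrazine hydrate (Et3N, EtOH, reflux) to the C9 hydrazone F4. Barton iodination (I2, tetramethylguanidine, THF, 0 °C) should give the 9-iodo-7-ene F5. Negishi coupling of F5 with alkylzinc 16 (PdCl2(dppf), THF/NMP, 50 °C) then gives 17.

Step 15. The trans-fused cyclopentenone 19 may epimerise at C5 (its hydrogen is α to the C6 carbonyl) during oxidation or reduction, or hydride delivery may show poor facial selectivity. The fallback inverts C6 by substitution instead; it sets out from 18 and comes back at 22. Diol 18 is acetylated selectively at the unhindered C2 hydroxyl (Ac2O, pyridine, 0 °C) to the 2α-acetoxy-6α-ol F6. A Mitsunobu reaction with isovaleric acid (PPh3, DIAD, toluene, 0 °C → rt) should then install the isovalerate at C6 with inversion to give 22.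

Further compounds
F1 | step 18 | dibromocyclopropane of diol 20 (2α,6β-diol, C8Br2 on the α face) | C[C@]12C[C@@H](O)CC(C)(C)[C@@H]1[C@H](O)[C@H]3C(Br)(Br)[C@@]23CC/C(C)=C/C(=O)OCC[Si](C)(C)C
F2 | step 18 | 2-acetate of F1 (6β-hydroxy dibromocyclopropane) | C[C@]12C[C@@H](OC(C)=O)CC(C)(C)[C@@H]1[C@H](O)[C@H]3C(Br)(Br)[C@@]23CC/C(C)=C/C(=O)OCC[Si](C)(C)C
F3 | step 18 | 7α,8-dibromo-2α-acetoxy-6β-isovaleryloxy 8-ene TMSE enoate | CC(=O)O[C@H]1CC(C)(C)[C@@H]2[C@H](OC(=O)CC(C)C)[C@@H](Br)C(Br)=C(CC/C(C)=C/C(=O)OCC[Si](C)(C)C)[C@@]2(C)C1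
F4 | step 8 | C9 hydrazone of ketone 9 | C[C@]12C[C@@H](O[Si](C)(C)C(C)(C)C)CC(C)(C)[C@@H]1[C@@H](O[Si](C)(C)C(C)(C)C)C/C2=N\N
F5 | step 8 | 2α,6α-bis(TBSO) 9-iodo-7-ene | C[C@]12C[C@@H](O[Si](C)(C)C(C)(C)C)CC(C)(C)[C@@H]1[C@@H](O[Si](C)(C)C(C)(C)C)C=C2I
F6 | step 15 | 2α-acetoxy 6α-hydroxy 7-ene TMSE enoate | C[C@]12C[C@@H](OC(C)=O)CC(C)(C)[C@@H]1[C@@H](O)C=C2CC/C(C)=C/C(=O)OCC[Si](C)(C)C
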